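**Retrosynthetic overview**
1. The only skeletal bond made is aryl C5'–CH2 of the prenyl group. It is disconnected by a retro-aromatic Claisen ([3,3]) to the 4'-O-(1,1-dimethylallyl) ether, where C5' is the only free ortho position.
2. The tertiary allyl aryl ether is disconnected at O–C to the 4'-phenol and a 1,1-dimethyl-π-allyl-palladium electrophile; this needs the more acidic 7-OH masked as a TIPS ether.
3. The flavanone core with C2 already (S) is the natural product (2S)-homoeriodictyol (1).
4. Ring order: no ring is built. Rings A, C and B all arrive in 1, and the C2 stereocenter is carried through under non-basic or buffered conditions.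

Assumption: 1 is bought as the enantiopure (2S) natural isolate in free-phenol form (the sodium salt is acidified and extracted first), and its ee is confirmed by chiral HPLC on receipt.

**Step 1**
Reactants: 1, (2S)-homoeriodictyol [(2S)-5,7-dihydroxy-2-(4-hydroxy-3-methoxyphenyl)chroman-4-one]; 2, chlorotriisopropylsilane (TIPSCl)
Product: 3, (2S)-5-hydroxy-2-(4-hydroxy-3-methoxyphenyl)-7-[(triisopropylsilyl)oxy]chroman-4-one
Conditions: TIPSCl (1.05 equiv), imidazole (2.2 equiv), DMF, 0 °C, 1–2 h
Reagents that add atoms: TIPSCl, CC(C)[Si](Cl)(C(C)C)C(C)C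
Why: Acidity-controlled regioselective silyl ether formation: the vinylogous-acid 7-OH (pKa ~7.5) is silylated, the chelated 5-OH and the hindered guaiacol 4'-OH (pKa ~10) are not, and imidazole is too weak a base to form the 4'-phenoxide that would open the C ring and racemise C2.

**Step 2**
Reactants: 4, 2-methylbut-3-en-2-ol; 5, di-tert-butyl dicarbonate (Boc2O)
Product: 6, tert-butyl (2-methylbut-3-en-2-yl) carbonate
Conditions: n-BuLi (1.0 equiv), THF, 0 °C; then Boc2O, 0 °C → rt
Reagents that add atoms: Boc2O, CC(C)(C)OC(=O)OC(=O)OC(C)(C)C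
Why: O-acylation of the lithium tertiary alkoxide by Boc2O gives the mixed carbonate cleanly, with no stereochemistry involved.

**Step 3**
Reactants: 3, 7-O-TIPS-homoeriodictyol; 6, tert-butyl (2-methylbut-3-en-2-yl) carbonate
Product: 7, (2S)-5-hydroxy-2-{3-methoxy-4-[(2-methylbut-3-en-2-yl)oxy]phenyl}-7-[(triisopropylsilyl)oxy]chroman-4-one
Conditions: Pd(PPh3)4 (5 mol %), 6 (1.5 equiv), THF, 0–4 °C, Ar, 6–12 h
Reagents that add atoms: carbonate 6, CC(C)(C)OC(=O)OC(C)(C)C=C
Why: Decarboxylative Tsuji–Trost O-allylation: the phenoxide is generated only catalytically and attacks the more substituted terminus of the 1,1-dimethyl-π-allyl-Pd at low temperature to give the kinetic tertiary ether, with no stoichiometric base, so C2 is untouched and the chelated 5-OH does not compete.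

**Step 4**
Reactants: 7, the 4'-O-(1,1-dimethylallyl) ether
Product: 8, (2S)-5-hydroxy-2-[4-hydroxy-3-methoxy-5-(3-methylbut-2-en-1-yl)phenyl]-7-[(triisopropylsilyl)oxy]chroman-4-one
Conditions: degassed PhMe (0.05 M), 110 °C, sealed tube, ~12 h
Reagents that add atoms: none
Why: Aromatic Claisen [3,3]-sigmatropic rearrangement: the gem-dimethyl ether rearranges at unusually low temperature, only the free C5' ortho position can re-aromatise (attack at the OMe-bearing C3' is reversible), and the allyl inversion gives the linear prenyl group; the neutral aprotic medium leaves C2 (S) intact.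

**Step 5**
Reactants: 8, the 7-O-TIPS-5'-prenylflavanone
Product: 9, (2S)-5,7-dihydroxy-2-[4-hydroxy-3-methoxy-5-(3-methylbut-2-en-1-yl)phenyl]chroman-4-one (target)
Conditions: TBAF (1.2 equiv), AcOH (1.5 equiv), THF, 0 °C, 30 min; pH 5 buffer work-up
Reagents that add atoms: none
Why: Fluoride-mediated desilylation of the activated aryl silyl ether is fast at 0 °C, and the AcOH buffer prevents phenoxide-driven retro-oxa-Michael racemisation at C2 and acid-type cyclisation of the ortho-prenylphenol to a chroman.

**Compound list**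
1 | (2S)-homoeriodictyol; (2S)-5,7-dihydroxy-2-(4-hydroxy-3-methoxyphenyl)chroman-4-one | COc1cc([C@@H]2CC(=O)c3c(O)cc(O)cc3O2)ccc1O | starting material
2 | chlorotriisopropylsilane (TIPSCl) | CC(C)[Si](Cl)(C(C)C)C(C)C | starting material
3 | (2S)-5-hydroxy-2-(4-hydroxy-3-methoxyphenyl)-7-[(triisopropylsilyl)oxy]chroman-4-one | COc1cc([C@@H]2CC(=O)c3c(O)cc(O[Si](C(C)C)(C(C)C)C(C)C)cc3O2)ccc1O | intermediate
4 | 2-methylbut-3-en-2-ol | CC(C)(O)C=C | starting material
5 | di-tert-butyl dicarbonate | CC(C)(C)OC(=O)OC(=O)OC(C)(C)C | starting material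
6 | tert-butyl (2-methylbut-3-en-2-yl) carbonate | CC(C)(C)OC(=O)OC(C)(C)C=C | intermediate
7 | (2S)-5-hydroxy-2-{3-methoxy-4-[(2-methylbut-3-en-2-yl)oxy]phenyl}-7-[(triisopropylsilyl)oxy]chroman-4-one | COc1cc([C@@H]2CC(=O)c3c(O)cc(O[Si](C(C)C)(C(C)C)C(C)C)cc3O2)ccc1OC(C)(C)C=C | intermediate
8 | (2S)-5-hydroxy-2-[4-hydroxy-3-methoxy-5-(3-methylbut-2-en-1-yl)phenyl]-7-[(triisopropylsilyl)oxy]chroman-4-one | COc1cc([C@@H]2CC(=O)c3c(O)cc(O[Si](C(C)C)(C(C)C)C(C)C)cc3O2)cc(CC=C(C)C)c1O | intermediate
9 | (2S)-5,7-dihydroxy-2-[4-hydroxy-3-methoxy-5-(3-methylbut-2-en-1-yl)phenyl]chroman-4-one | COc1cc([C@@H]2CC(=O)c3c(O)cc(O)cc3O2)cc(CC=C(C)C)c1O | target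

**Step count**
Total steps: 5 (four on the main line plus one reagent preparation).
Longest linear sequence: 4 (1 → 3 → 7 → 8 → 9).

**Three steps most likely to fail**
1. Step 3 (Pd O-tert-prenylation). Risks are linear O-prenyl ether from Pd-mediated isomerisation, a sluggish hindered guaiacol OH, and silyl transfer. Fallback: build the same ether 7 without π-allyl chemistry, by Cu-catalysed O-propargylation with 3-chloro-3-methylbut-1-yne (CuCl2 cat., DBU, MeCN, −5 °C, short contact) followed by Lindlar semi-hydrogenation of the 1,1-dimethylpropargyl ether.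
2. Step 4 (Claisen). Risks are loss of isoprene back to phenol 3, chroman formation, and partial erosion of ee at 110 °C. Fallback: make the plain 4'-O-allyl ether instead (Mitsunobu with allyl alcohol), run its fragmentation-free Claisen to the 5'-allyl phenol, then convert allyl to prenyl by olefin cross-metathesis with 2-methyl-2-butene (Grubbs II).
3. Step 1 (mono-silylation at O7). Risks are 7,4'-bis-silylation or 4'-O-silyl contamination. Fallback: mask O7 by Mitsunobu etherification with 2-(trimethylsilyl)ethanol (PPh3, DIAD, THF, 0 °C), which selects the most acidic phenol under neutral conditions. The 7-O-TMSE ether is carried through steps 3–4 and removed at the end with buffered fluoride.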